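**Retrosynthetic overview**
1. Labels: C1 = CH–O-angelate, C2=C3(Me), C4 = CH2, C5 = CH–OBz, C6 = ring-fusion CH, C7 = ring-fusion C(Me), C8/C9 = CH2, C10 = C(OH)iPr. The angelate is attached last; the seven-membered ring is opened across C2=C3 (ring-closing metathesis of a vinyl carbinol and a methallyl group).
2. The C1 carbinol comes from a vinyl ketone (CBS reduction). The C4–C5 bond and the C5 carbinol come from asymmetric methallylation of a cyclopentane aldehyde (fragment 1) with a methallyl nucleophile (fragment 2).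
3. The C10 carbinol comes from isopropyl addition to a cyclopentanone; the ring oxygen at C8, needed only to make C7 nucleophilic, is removed by Barton–McCombie deoxygenation.
4. C6 and C7 come from a trans-selective vinyl conjugate addition and enolate alkylation on (R)-4-silyloxy-2-methylcyclopentenone, itself made by Piancatelli rearrangement of a furyl carbinol and lipase resolution.
5. Ring order: five-membered ring first (steps 1–2), seven-membered ring last (step 21).

Assumption: the lipase acylates the (R)-enantiomer of the racemic hydroxy enone, as it does for 4-hydroxycyclopent-2-enone; the configuration is checked (rotation, Mosher ester) before going on.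

**Route**

Step 1
Reactants: 1 1-(furan-2-yl)ethanol (racemic)
Product: 2 (±)-trans-4-hydroxy-5-methylcyclopent-2-en-1-one
Conditions: ZnCl2, H2O/dioxane, pH 5–6, reflux
Reagents that add atoms: water (O)
Why: Piancatelli rearrangement, in which loss of the carbinol OH, addition of water to the furan, ring opening and conrotatory 4π electrocyclization of the hydroxypentadienyl cation give the trans hydroxy enone as a racemate.

Step 2
Reactants: 2 (±)-trans-4-hydroxy-5-methylcyclopent-2-en-1-one
Product: 3 (±)-4-hydroxy-2-methylcyclopent-2-en-1-one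
Conditions: K2HPO4/KH2PO4 buffer (pH 8), H2O/dioxane, 50 °C
Reagents that add atoms: water (O)
Why: Base-mediated elimination and conjugate re-addition of water through 2-methylcyclopentadienone (net enone isomerization) gives the more stable trisubstituted enone, the carbinol center staying racemic.

Step 3
Reactants: 3 (±)-4-hydroxy-2-methylcyclopent-2-en-1-one
Product: 4 (1R)-3-methyl-4-oxocyclopent-2-en-1-yl acetate
Conditions: vinyl acetate, Burkholderia cepacia lipase, t-BuOMe, 30 °C, stopped near 45% conversion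
Reagents that add atoms: vinyl acetate (CC(=O)OC=C)
Why: Lipase-catalysed kinetic resolution by irreversible transesterification acylates the (R)-alcohol selectively (Kazlauskas rule), which fixes the absolute configuration of the carbinol carbon (later C10) that relays chirality to C6 and C7, and the unreacted (S)-alcohol is removed by chromatography.

Step 4
Reactants: 4 (1R)-3-methyl-4-oxocyclopent-2-en-1-yl acetate
Product: 5 (4R)-4-hydroxy-2-methylcyclopent-2-en-1-one
Conditions: MeOH, immobilized Candida antarctica lipase B, t-BuOMe, 30 °C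
Reagents that add atoms: none
Why: Enzymatic transesterification (methanolysis) removes the acetate under neutral conditions that avoid β-elimination and, having the same (R)-preference, raises the ee further without touching the stereocenter.

Step 5
Reactants: 5 (4R)-4-hydroxy-2-methylcyclopent-2-en-1-one
Product: 6 (4R)-4-[(tert-butyldimethylsilyl)oxy]-2-methylcyclopent-2-en-1-one
Conditions: t-BuMe2SiCl, imidazole, DMF, 0 °C to rt
Reagents that add atoms: tert-butyldimethylsilyl chloride (CC(C)(C)[Si](C)(C)Cl)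
Why: Silyl ether formation installs the bulky group that will direct the conjugate addition and that is not a leaving group under cuprate conditions.

Step 6
Reactants: 6 (4R)-4-[(tert-butyldimethylsilyl)oxy]-2-methylcyclopent-2-en-1-one; 7 vinylmagnesium bromide
Product: 8 (3R,4R)-4-[(tert-butyldimethylsilyl)oxy]-3-ethenyl-2-methyl-1-[(trimethylsilyl)oxy]cyclopent-1-ene
Conditions: CuBr·SMe2 (10 mol%), Me3SiCl, HMPA, THF, −78 °C; Et3N quench
Reagents that add atoms: chlorotrimethylsilane (C[Si](C)(C)Cl)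
Why: Copper-catalysed conjugate addition with in situ silylation adds the vinyl group to C6 anti to the neighbouring silyloxy group (setting C6) and traps the tetrasubstituted enolate regiospecifically as the C7=C8 silyl enol ether.

Step 7
Reactants: 8 (3R,4R)-4-[(tert-butyldimethylsilyl)oxy]-3-ethenyl-2-methyl-1-[(trimethylsilyl)oxy]cyclopent-1-ene; 9 trimethyl orthoformate
Product: 10 (2S,3R,4R)-4-[(tert-butyldimethylsilyl)oxy]-2-(dimethoxymethyl)-3-ethenyl-2-methylcyclopentan-1-one
Conditions: Me3SiOTf (10 mol%), CH2Cl2, −78 °C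
Reagents that add atoms: none
Why: Mukaiyama-type C-alkylation of the silyl enol ether by the dimethoxycarbenium ion occurs at C7 anti to the adjacent vinyl group, creating the quaternary center with the masked C1 aldehyde trans to the C6 substituent and the methyl cis to it, as the trans ring fusion requires.

Step 8
Reactants: 10 (2S,3R,4R)-4-[(tert-butyldimethylsilyl)oxy]-2-(dimethoxymethyl)-3-ethenyl-2-methylcyclopentan-1-one
Product: 11 (2R,3R,4R)-4-[(tert-butyldimethylsilyl)oxy]-2-(dimethoxymethyl)-3-ethenyl-2-methylcyclopentan-1-ol (mixture of C1 epimers)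
Conditions: NaBH4, MeOH, 0 °C
Reagents that add atoms: none
Why: Borohydride reduction of the ketone gives the alcohol needed for deoxygenation, and the new carbinol configuration is irrelevant because that center becomes CH2 two steps later.

Step 9
Reactants: 11 (2R,3R,4R)-4-[(tert-butyldimethylsilyl)oxy]-2-(dimethoxymethyl)-3-ethenyl-2-methylcyclopentan-1-ol (mixture of C1 epimers)
Product: 12 O-[(2R,3R,4R)-4-[(tert-butyldimethylsilyl)oxy]-2-(dimethoxymethyl)-3-ethenyl-2-methylcyclopentyl] 1H-imidazole-1-carbothioate (mixture of C1 epimers)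
Conditions: 1,1'-thiocarbonyldiimidazole, DMAP, ClCH2CH2Cl, 80 °C
Reagents that add atoms: 1,1'-thiocarbonyldiimidazole (S=C(n1ccnc1)n1ccnc1)
Why: Thioacylation under non-basic conditions gives the thiocarbonyl derivative for radical deoxygenation without retro-aldol or elimination of the silyloxy group.

Step 10
Reactants: 12 O-[(2R,3R,4R)-4-[(tert-butyldimethylsilyl)oxy]-2-(dimethoxymethyl)-3-ethenyl-2-methylcyclopentyl] 1H-imidazole-1-carbothioate (mixture of C1 epimers)
Product: 13 tert-butyl{[(1R,2R,3S)-3-(dimethoxymethyl)-2-ethenyl-3-methylcyclopentyl]oxy}dimethylsilane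
Conditions: Bu3SnH, AIBN, toluene, 110 °C
Reagents that add atoms: none
Why: Barton–McCombie deoxygenation, in which the stannyl radical adds to C=S and the released secondary C8 radical abstracts hydrogen from Bu3SnH, removes the ring oxygen at C8 while leaving all stereocenters untouched.

Step 11
Reactants: 13 tert-butyl{[(1R,2R,3S)-3-(dimethoxymethyl)-2-ethenyl-3-methylcyclopentyl]oxy}dimethylsilane
Product: 14 (1R,2R,3S)-3-(dimethoxymethyl)-2-ethenyl-3-methylcyclopentan-1-ol
Conditions: Bu4NF, THF, rt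
Reagents that add atoms: none
Why: Fluoride-mediated desilylation frees the C10 alcohol, and the acetal and alkene are inert to it.

Step 12
Reactants: 14 (1R,2R,3S)-3-(dimethoxymethyl)-2-ethenyl-3-methylcyclopentan-1-ol
Product: 15 (2R,3S)-3-(dimethoxymethyl)-2-ethenyl-3-methylcyclopentan-1-one
Conditions: Dess–Martin periodinane, NaHCO3, CH2Cl2, 0 °C; used crude at once
Reagents that add atoms: none
Why: Dess–Martin oxidation under buffered, non-basic conditions gives the β,γ-unsaturated ketone without epimerizing C6 or moving the alkene into conjugation.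

Step 13
Reactants: 15 (2R,3S)-3-(dimethoxymethyl)-2-ethenyl-3-methylcyclopentan-1-one; 16 isopropylmagnesium chloride
Product: 17 (1R,2R,3S)-3-(dimethoxymethyl)-2-ethenyl-3-methyl-1-(propan-2-yl)cyclopentan-1-ol
Conditions: CeCl3 (anhydrous, premixed with 16), THF, −78 °C
Reagents that add atoms: none
Why: Organocerium 1,2-addition (Imamoto conditions) is weakly basic enough for this enolizable ketone and attacks C10 from the face anti to the adjacent C6 vinyl group, placing isopropyl trans and hydroxyl cis to the C6 substituent.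

Step 14
Reactants: 17 (1R,2R,3S)-3-(dimethoxymethyl)-2-ethenyl-3-methyl-1-(propan-2-yl)cyclopentan-1-ol
Product: 19 (1R,2S,5R)-2-(dimethoxymethyl)-5-hydroxy-2-methyl-5-(propan-2-yl)cyclopentane-1-carbaldehyde, via secondary ozonide 18 (not isolated)
Conditions: O3, CH2Cl2, −78 °C; then PPh3, −78 °C to rt; used crude
Reagents that add atoms: ozone ([O-][O+]=O)
Why: Ozonolysis (cycloaddition to the ozonide and reductive cleavage by PPh3) converts the vinyl group into the C5 aldehyde under neutral conditions that leave C6 and the tertiary alcohol intact.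

Step 15
Reactants: 19 (1R,2S,5R)-2-(dimethoxymethyl)-5-hydroxy-2-methyl-5-(propan-2-yl)cyclopentane-1-carbaldehyde; 20 (2-methylallyl)magnesium chloride
Product: 22 (1R,2S,3S)-3-(dimethoxymethyl)-2-[(1S)-1-hydroxy-3-methylbut-3-en-1-yl]-3-methyl-1-(propan-2-yl)cyclopentan-1-ol, via diisopinocampheylborinate ester 21 (not isolated)
Conditions: (−)-Ipc2BOMe (from (+)-α-pinene), Et2O, 0 °C, then 19 at −78 °C; NaOH, H2O2 work-up
Reagents that add atoms: none
Why: Brown asymmetric carbonyl allylation joins fragment 1 (aldehyde) and fragment 2 (methallyl), the allylborane formed in the flask adding through a chair six-membered transition state under reagent control to the Si face of the aldehyde to form the C4–C5 bond and the (S)-carbinol at C5.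

Step 16
Reactants: 22 (1R,2S,3S)-3-(dimethoxymethyl)-2-[(1S)-1-hydroxy-3-methylbut-3-en-1-yl]-3-methyl-1-(propan-2-yl)cyclopentan-1-ol; 23 benzoyl chloride
Product: 24 (1S)-1-[(1S,2S,5R)-2-(dimethoxymethyl)-5-hydroxy-2-methyl-5-(propan-2-yl)cyclopentyl]-3-methylbut-3-en-1-yl benzoate
Conditions: pyridine, DMAP (cat.), CH2Cl2, 0 °C to rt
Reagents that add atoms: none
Why: DMAP-catalysed acylation benzoylates the secondary C5 alcohol with retention, while the hindered tertiary C10 alcohol does not react.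

Step 17
Reactants: 24 (1S)-1-[(1S,2S,5R)-2-(dimethoxymethyl)-5-hydroxy-2-methyl-5-(propan-2-yl)cyclopentyl]-3-methylbut-3-en-1-yl benzoate
Product: 25 (1S)-1-[(1S,2S,5R)-2-formyl-5-hydroxy-2-methyl-5-(propan-2-yl)cyclopentyl]-3-methylbut-3-en-1-yl benzoate
Conditions: p-TsOH·H2O (cat.), acetone/H2O, 40 °C
Reagents that add atoms: water (O)
Why: Mild acid-catalysed acetal hydrolysis unmasks the non-enolizable C1 aldehyde, which cannot form a hemiacetal with the C10 hydroxyl because the two groups sit on opposite faces of the ring.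

Step 18
Reactants: 25 (1S)-1-[(1S,2S,5R)-2-formyl-5-hydroxy-2-methyl-5-(propan-2-yl)cyclopentyl]-3-methylbut-3-en-1-yl benzoate; 26 vinyl bromide
Product: 27 (1S)-1-[(1S,2S,5R)-5-hydroxy-2-(1-hydroxyprop-2-en-1-yl)-2-methyl-5-(propan-2-yl)cyclopentyl]-3-methylbut-3-en-1-yl benzoate (mixture of carbinol epimers)
Conditions: CrCl2, NiCl2 (1 mol%), DMF, rt
Reagents that add atoms: none
Why: Nozaki–Hiyama–Kishi vinylation adds the vinylchromium species chemoselectively to the aldehyde in the presence of the benzoate and the free tertiary alcohol, and the C1 epimers are carried on together because C1 is reset in the next two steps.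

Step 19
Reactants: 27 (1S)-1-[(1S,2S,5R)-5-hydroxy-2-(1-hydroxyprop-2-en-1-yl)-2-methyl-5-(propan-2-yl)cyclopentyl]-3-methylbut-3-en-1-yl benzoate (mixture of carbinol epimers)
Product: 28 (1S)-1-[(1S,2S,5R)-5-hydroxy-2-methyl-5-(propan-2-yl)-2-(prop-2-enoyl)cyclopentyl]-3-methylbut-3-en-1-yl benzoate
Conditions: Dess–Martin periodinane, NaHCO3, CH2Cl2, 0 °C
Reagents that add atoms: none
Why: Dess–Martin oxidation of the allylic alcohols converges both epimers on one vinyl ketone, the tertiary alcohol being inert.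

Step 20
Reactants: 28 (1S)-1-[(1S,2S,5R)-5-hydroxy-2-methyl-5-(propan-2-yl)-2-(prop-2-enoyl)cyclopentyl]-3-methylbut-3-en-1-yl benzoate
Product: 29 (1S)-1-{(1S,2S,5R)-5-hydroxy-2-[(1R)-1-hydroxyprop-2-en-1-yl]-2-methyl-5-(propan-2-yl)cyclopentyl}-3-methylbut-3-en-1-yl benzoate
Conditions: (S)-2-methyl-CBS-oxazaborolidine (0.5 equiv), catecholborane, toluene, −78 °C
Reagents that add atoms: none
Why: Corey–Bakshi–Shibata reduction, with the quaternary C7 as the large and the vinyl group as the small ketone substituent, delivers hydride under catalyst control to give the (R)-allylic alcohol at C1, and catecholborane at −78 °C does not hydroborate the alkenes.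

Step 21
Reactants: 29 (1S)-1-{(1S,2S,5R)-5-hydroxy-2-[(1R)-1-hydroxyprop-2-en-1-yl]-2-methyl-5-(propan-2-yl)cyclopentyl}-3-methylbut-3-en-1-yl benzoate
Product: 30 (3R,3aS,4S,8R,8aS)-3,8-dihydroxy-6,8a-dimethyl-3-(propan-2-yl)-1,2,3,3a,4,5,8,8a-octahydroazulen-4-yl benzoate
Conditions: second-generation Grubbs catalyst RuCl2(=CHPh)(PCy3)(H2IMes) (10 mol%), CH2Cl2 (2 mM), 40 °C
Reagents that add atoms: none
Why: Ring-closing olefin metathesis between the vinyl carbinol and the methallyl group closes the trans-fused seven-membered ring with the trisubstituted C2=C3 alkene and loses ethene, no stereocenter being involved.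

Step 22
Reactants: 30 (3R,3aS,4S,8R,8aS)-3,8-dihydroxy-6,8a-dimethyl-3-(propan-2-yl)-1,2,3,3a,4,5,8,8a-octahydroazulen-4-yl benzoate; 31 angelic acid
Product: 32 (3R,3aS,4S,8R,8aS)-4-(benzoyloxy)-3-hydroxy-6,8a-dimethyl-3-(propan-2-yl)-1,2,3,3a,4,5,8,8a-octahydroazulen-8-yl (2Z)-2-methylbut-2-enoate
Conditions: 2,4,6-trichlorobenzoyl chloride, Et3N, toluene, rt (31 activated first); then 30, 80 °C, no DMAP
Reagents that add atoms: none
Why: Yamaguchi-type esterification through the mixed anhydride without a nucleophilic catalyst acylates the secondary C1 alcohol with retention, keeps the Z geometry of the angelate and leaves the tertiary C10 alcohol free.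

**Compound list**

1 | 1-(furan-2-yl)ethanol (racemic) | CC(O)c1ccco1 | starting material
2 | (±)-trans-4-hydroxy-5-methylcyclopent-2-en-1-one (racemate, one enantiomer drawn) | C[C@H]1[C@H](O)C=CC1=O | intermediate
3 | (±)-4-hydroxy-2-methylcyclopent-2-en-1-one | CC1=CC(O)CC1=O | intermediate
4 | (1R)-3-methyl-4-oxocyclopent-2-en-1-yl acetate | CC1=C[C@H](OC(C)=O)CC1=O | intermediate
5 | (4R)-4-hydroxy-2-methylcyclopent-2-en-1-one | CC1=C[C@H](O)CC1=O | intermediate
6 | (4R)-4-[(tert-butyldimethylsilyl)oxy]-2-methylcyclopent-2-en-1-one | CC1=C[C@H](O[Si](C)(C)C(C)(C)C)CC1=O | intermediate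
7 | vinylmagnesium bromide | C=C[Mg]Br | starting material
8 | (3R,4R)-4-[(tert-butyldimethylsilyl)oxy]-3-ethenyl-2-methyl-1-[(trimethylsilyl)oxy]cyclopent-1-ene | C=C[C@@H]1C(C)=C(O[Si](C)(C)C)C[C@H]1O[Si](C)(C)C(C)(C)C | intermediate
9 | trimethyl orthoformate | COC(OC)OC | starting material
10 | (2S,3R,4R)-4-[(tert-butyldimethylsilyl)oxy]-2-(dimethoxymethyl)-3-ethenyl-2-methylcyclopentan-1-one | C=C[C@@H]1[C@](C(OC)OC)(C)C(=O)C[C@H]1O[Si](C)(C)C(C)(C)C | intermediate
11 | (2R,3R,4R)-4-[(tert-butyldimethylsilyl)oxy]-2-(dimethoxymethyl)-3-ethenyl-2-methylcyclopentan-1-ol (mixture of C1 epimers) | C=C[C@@H]1[C@](C(OC)OC)(C)C(O)C[C@H]1O[Si](C)(C)C(C)(C)C | intermediate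
12 | O-[(2R,3R,4R)-4-[(tert-butyldimethylsilyl)oxy]-2-(dimethoxymethyl)-3-ethenyl-2-methylcyclopentyl] 1H-imidazole-1-carbothioate (mixture of C1 epimers) | C=C[C@@H]1[C@](C(OC)OC)(C)C(OC(=S)n2ccnc2)C[C@H]1O[Si](C)(C)C(C)(C)C | intermediate
13 | tert-butyl{[(1R,2R,3S)-3-(dimethoxymethyl)-2-ethenyl-3-methylcyclopentyl]oxy}dimethylsilane | C=C[C@@H]1[C@](C(OC)OC)(C)CC[C@H]1O[Si](C)(C)C(C)(C)C | intermediate
14 | (1R,2R,3S)-3-(dimethoxymethyl)-2-ethenyl-3-methylcyclopentan-1-ol | C=C[C@@H]1[C@](C(OC)OC)(C)CC[C@H]1O | intermediate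
15 | (2R,3S)-3-(dimethoxymethyl)-2-ethenyl-3-methylcyclopentan-1-one | C=C[C@@H]1[C@](C(OC)OC)(C)CCC1=O | intermediate
16 | isopropylmagnesium chloride | CC(C)[Mg]Cl | starting material
17 | (1R,2R,3S)-3-(dimethoxymethyl)-2-ethenyl-3-methyl-1-(propan-2-yl)cyclopentan-1-ol | C=C[C@@H]1[C@](C(OC)OC)(C)CC[C@@]1(O)C(C)C | intermediate
18 | secondary ozonide (1,2,4-trioxolane) of 17, not isolated | C1OOC(O1)[C@@H]2[C@](C(OC)OC)(C)CC[C@@]2(O)C(C)C | intermediate
19 | (1R,2S,5R)-2-(dimethoxymethyl)-5-hydroxy-2-methyl-5-(propan-2-yl)cyclopentane-1-carbaldehyde | O=C[C@@H]1[C@](C(OC)OC)(C)CC[C@@]1(O)C(C)C | intermediate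
20 | (2-methylallyl)magnesium chloride | CC(=C)C[Mg]Cl | starting material
21 | diisopinocampheylborinate ester of 22, not isolated | C=C(C)C[C@H](OB([C@@H]3C[C@@H]4C[C@H]([C@H]3C)C4(C)C)[C@@H]5C[C@@H]6C[C@H]([C@H]5C)C6(C)C)[C@@H]1[C@](C(OC)OC)(C)CC[C@@]1(O)C(C)C | intermediate
22 | (1R,2S,3S)-3-(dimethoxymethyl)-2-[(1S)-1-hydroxy-3-methylbut-3-en-1-yl]-3-methyl-1-(propan-2-yl)cyclopentan-1-ol | C=C(C)C[C@H](O)[C@@H]1[C@](C(OC)OC)(C)CC[C@@]1(O)C(C)C | intermediate
23 | benzoyl chloride | O=C(Cl)c1ccccc1 | starting material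
24 | (1S)-1-[(1S,2S,5R)-2-(dimethoxymethyl)-5-hydroxy-2-methyl-5-(propan-2-yl)cyclopentyl]-3-methylbut-3-en-1-yl benzoate | C=C(C)C[C@H](OC(=O)c2ccccc2)[C@@H]1[C@](C(OC)OC)(C)CC[C@@]1(O)C(C)C | intermediate
25 | (1S)-1-[(1S,2S,5R)-2-formyl-5-hydroxy-2-methyl-5-(propan-2-yl)cyclopentyl]-3-methylbut-3-en-1-yl benzoate | C=C(C)C[C@H](OC(=O)c2ccccc2)[C@@H]1[C@](C=O)(C)CC[C@@]1(O)C(C)C | intermediate
26 | vinyl bromide | C=CBr | starting material
27 | (1S)-1-[(1S,2S,5R)-5-hydroxy-2-(1-hydroxyprop-2-en-1-yl)-2-methyl-5-(propan-2-yl)cyclopentyl]-3-methylbut-3-en-1-yl benzoate (mixture of carbinol epimers) | C=C(C)C[C@H](OC(=O)c2ccccc2)[C@@H]1[C@](C(O)C=C)(C)CC[C@@]1(O)C(C)C | intermediate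
28 | (1S)-1-[(1S,2S,5R)-5-hydroxy-2-methyl-5-(propan-2-yl)-2-(prop-2-enoyl)cyclopentyl]-3-methylbut-3-en-1-yl benzoate | C=C(C)C[C@H](OC(=O)c2ccccc2)[C@@H]1[C@](C(=O)C=C)(C)CC[C@@]1(O)C(C)C | intermediate
29 | (1S)-1-{(1S,2S,5R)-5-hydroxy-2-[(1R)-1-hydroxyprop-2-en-1-yl]-2-methyl-5-(propan-2-yl)cyclopentyl}-3-methylbut-3-en-1-yl benzoate | C=C(C)C[C@H](OC(=O)c2ccccc2)[C@@H]1[C@]([C@H](O)C=C)(C)CC[C@@]1(O)C(C)C | intermediate
30 | (3R,3aS,4S,8R,8aS)-3,8-dihydroxy-6,8a-dimethyl-3-(propan-2-yl)-1,2,3,3a,4,5,8,8a-octahydroazulen-4-yl benzoate | O[C@@H]1C=C(C)C[C@H](OC(=O)c2ccccc2)[C@@H]2[C@]1(C)CC[C@@]2(O)C(C)C | intermediate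
31 | angelic acid, (2Z)-2-methylbut-2-enoic acid | C/C=C(/C)C(=O)O | starting material
32 | (3R,3aS,4S,8R,8aS)-4-(benzoyloxy)-3-hydroxy-6,8a-dimethyl-3-(propan-2-yl)-1,2,3,3a,4,5,8,8a-octahydroazulen-8-yl (2Z)-2-methylbut-2-enoate | C/C=C(/C)C(=O)O[C@@H]1C=C(C)C[C@H](OC(=O)c2ccccc2)[C@@H]2[C@]1(C)CC[C@@]2(O)C(C)C | target

**Step count and risks**

Total steps: 22. Longest linear sequence: 22 steps (1 to 32; the route is fully linear, with 7, 9, 16, 20, 23, 26 and 31 entering as purchased partners).

Steps most likely to fail: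

Step 13 (with step 12 before it). The β,γ-unsaturated ketone 15 can epimerize at C6 or conjugate, and the hindered ketone may enolize instead of adding isopropyl. The fallback sets out from 13 and comes back at 22; it builds the C5 side chain first so that the ketone is no longer β,γ-unsaturated. Ozonolysis of 13 (O3, CH2Cl2, −78 °C; PPh3) gives the silyloxy aldehyde F1. Methallylboration of F1 with 20 and (−)-Ipc2BOMe gives the homoallylic alcohol F2. 4-Methoxybenzyl trichloroacetimidate with La(OTf)3 gives the 4-methoxybenzyl ether F3. Bu4NF gives the ring alcohol F4, and Dess–Martin oxidation gives the β-alkoxy ketone F5. Addition of 16 with CeCl3 anti to the side chain gives the tertiary alcohol F6, and DDQ in CH2Cl2/pH 7 buffer removes the ether to give 22.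

Step 15. The β-hydroxy aldehyde 19 is hindered and prone to retro-aldol cleavage or dehydration, and the substrate may oppose the reagent's facial preference.

Step 22. The C1 alcohol is neopentylic and allylic, so acylation is slow, and angelates isomerize easily to tiglates during activation. The fallback sets out from 30 and comes back at 32; it builds the Z alkene after the ester bond is made. DCC/DMAP coupling of 30 with 2-[bis(2,2,2-trifluoroethoxy)phosphoryl]propanoic acid gives the phosphonopropanoate ester F7. Still–Gennari olefination of F7 (KN(SiMe3)2, 18-crown-6, THF, −78 °C, then acetaldehyde) gives the Z-configured 2-methylbut-2-enoate 32.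

**Further compounds**

F1 | step 13 | (1R,2S,5R)-5-[(tert-butyldimethylsilyl)oxy]-2-(dimethoxymethyl)-2-methylcyclopentane-1-carbaldehyde | O=C[C@@H]1[C@](C(OC)OC)(C)CC[C@H]1O[Si](C)(C)C(C)(C)C
F2 | step 13 | (1S)-1-[(1S,2S,5R)-5-[(tert-butyldimethylsilyl)oxy]-2-(dimethoxymethyl)-2-methylcyclopentyl]-3-methylbut-3-en-1-ol | C=C(C)C[C@H](O)[C@@H]1[C@](C(OC)OC)(C)CC[C@H]1O[Si](C)(C)C(C)(C)C
F3 | step 13 | 4-methoxybenzyl ether of F2 | C=C(C)C[C@H](OCc2ccc(OC)cc2)[C@@H]1[C@](C(OC)OC)(C)CC[C@H]1O[Si](C)(C)C(C)(C)C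
F4 | step 13 | ring alcohol from desilylation of F3 | C=C(C)C[C@H](OCc2ccc(OC)cc2)[C@@H]1[C@](C(OC)OC)(C)CC[C@H]1O
F5 | step 13 | cyclopentanone from oxidation of F4 | C=C(C)C[C@H](OCc2ccc(OC)cc2)[C@@H]1[C@](C(OC)OC)(C)CCC1=O
F6 | step 13 | 4-methoxybenzyl ether of 22 | C=C(C)C[C@H](OCc2ccc(OC)cc2)[C@@H]1[C@](C(OC)OC)(C)CC[C@@]1(O)C(C)C
F7 | step 22 | 2-[bis(2,2,2-trifluoroethoxy)phosphoryl]propanoate ester of 30 at the C1 hydroxyl (mixture of epimers at the phosphonate-bearing carbon) | CC(C(=O)O[C@@H]1C=C(C)C[C@H](OC(=O)c2ccccc2)[C@@H]2[C@]1(C)CC[C@@]2(O)C(C)C)P(=O)(OCC(F)(F)F)OCC(F)(F)F
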